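**Plan**

- Labels: U = upper flavan unit (rings A, C, B); L = lower epicatechin unit (rings D, F, E). After debenzylation the retrosynthesis cuts ring C at U-O1–U-C2 and U-C3–U-C4, then U-C4–L-C8, then the aryl–carbonyl bond of the two-carbon partner.
- Enabling feature: ring C is a benzopyran whose U-C4 already carries ring D, so U-O1, U-C8a, U-C4a and U-C4 are the four atoms of a ring A ortho-quinone methide, and U-C2/U-C3 are an α-oxygenated enol ether.
- Forward: rings D, F, E come intact from (−)-epicatechin and rings A and B from two arenes. The 8-lithiated penta-O-benzylepicatechin adds to a salicylaldehyde (U-C4–L-C8), and an acid-catalysed oxa-[4+2] cycloaddition closes ring C as a hemiketal.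
- U-C2 is then set through the open keto-phenol tautomer (chelate reduction, Mitsunobu re-closure of U-O1–U-C2) rather than by hydride addition to the closed oxocarbenium ion, because hydride would have to enter syn to ring D there.
- Stereochemistry: L-C2/L-C3 are bought; U-C4 comes from the chiral phosphate (any U-C4 epimer is a separable diastereomer); U-C3 from the exo benzyloxy group in the cycloaddition (3,4-trans); U-C2 from anti-selective reduction then SN2 inversion (2,3-cis).

Key step: step 7

Assumption: the (R)-enantiomer of the phosphoric acid is taken as the one that directs the enol ether to the quinone methide face giving (4R); if the sense is opposite, the (S)-enantiomer is used with no other change.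

**Route**

Step 1
Reactants: 1 (−)-epicatechin
Product: 2 5,7,3',4'-tetra-O-benzyl-(−)-epicatechin
Conditions: BnBr, K2CO3, DMF, 0 °C to rt
Reagents that add atoms: benzyl bromide, BrCc1ccccc1
Why: Williamson etherification in which carbonate deprotonates only the four phenols, so the secondary L-C3 hydroxyl stays free and no stereocentre is touched.

Step 2
Reactants: 2 5,7,3',4'-tetra-O-benzyl-(−)-epicatechin
Product: 3 3,5,7,3',4'-penta-O-benzyl-(−)-epicatechin
Conditions: NaH, BnBr, Bu4NI (cat.), DMF, 0 °C to rt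
Reagents that add atoms: benzyl bromide, BrCc1ccccc1
Why: Williamson etherification of the remaining secondary alcohol through its sodium alkoxide, with L-C2 no longer epimerisable because all phenols are capped.

Step 3
Reactants: 3 3,5,7,3',4'-penta-O-benzyl-(−)-epicatechin
Product: 4 8-bromo-3,5,7,3',4'-penta-O-benzyl-(−)-epicatechin
Conditions: NBS, CH2Cl2, −78 °C to 0 °C
Reagents that add atoms: N-bromosuccinimide, O=C1CCC(=O)N1Br
Why: electrophilic aromatic bromination of the phloroglucinol-type ring D, which is far more electron-rich than ring E and is known to react at L-C8 rather than L-C6 in benzylated (epi)catechins.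

Step 4
Reactants: 4 8-bromo-3,5,7,3',4'-penta-O-benzyl-(−)-epicatechin; 5 4-(benzyloxy)-2-hydroxybenzaldehyde
Product: 8 [4-(benzyloxy)-2-hydroxyphenyl](penta-O-benzylepicatechin-8-yl)methanol (both carbinol epimers), via 8-lithio arene 6 (not isolated), via sodium phenoxide 7 (not isolated)
Conditions: 4, n-BuLi, THF, −78 °C; then 7 (from 5, NaH, THF, 0 °C), −78 °C to 0 °C; sat. aq NH4Cl
Reagents that add atoms: none
Why: bromine–lithium exchange followed by 1,2-addition of the aryllithium to the aldehyde, with the phenol held as its sodium salt so that 6 is not protonated, and with no need to control the carbinol centre because it becomes trigonal in step 7.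

Step 5
Reactants: 9 2-(benzyloxy)-N-methoxy-N-methylacetamide; 10 4-(benzyloxy)phenylmagnesium bromide
Product: 12 2-(benzyloxy)-1-[4-(benzyloxy)phenyl]ethanone, via magnesium hemiaminal chelate 11 (not isolated)
Conditions: THF, 0 °C; sat. aq NH4Cl
Reagents that add atoms: none
Why: Weinreb ketone synthesis, in which the five-membered magnesium chelate blocks over-addition and releases the ketone only on work-up.

Step 6
Reactants: 12 2-(benzyloxy)-1-[4-(benzyloxy)phenyl]ethanone
Product: 13 (Z)-{2-(benzyloxy)-1-[4-(benzyloxy)phenyl]ethenyl}oxy(trimethyl)silane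
Conditions: Me3SiOTf, Et3N, CH2Cl2, 0 °C; pentane, filtration; used without chromatography
Reagents that add atoms: trimethylsilyl trifluoromethanesulfonate, C[Si](C)(C)OS(=O)(=O)C(F)(F)F
Why: soft enolisation with O-silylation of an aryl ketone, expected to favour the Z isomer (both oxygens cis) because the aryl group then avoids allylic strain with the benzyloxy group.

Step 7
Reactants: 8 [4-(benzyloxy)-2-hydroxyphenyl](penta-O-benzylepicatechin-8-yl)methanol; 13 (Z)-silyl enol ether
Product: 16 (2S,3R,4R)-3,7-bis(benzyloxy)-2-[4-(benzyloxy)phenyl]-4-(penta-O-benzylepicatechin-8-yl)chroman-2-ol (3,4-trans hemiketal), via ortho-quinone methide 14 (not isolated), via trimethylsilyl ketal 15 (not isolated)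
Conditions: (R)-3,3'-bis(2,4,6-triisopropylphenyl)-1,1'-binaphthyl-2,2'-diyl hydrogen phosphate (10 mol %), 13 (2.5 equiv), 4 Å molecular sieves, toluene, −20 °C; then AcOH–H2O–THF, 0 °C
Reagents that add atoms: none
Why: The phosphoric acid dehydrates 8 to the (E)-ortho-quinone methide 14, helped by the electron-rich ring D on U-C4, and stays hydrogen-bonded to its carbonyl oxygen (the later U-O1) while U-C3 of the enol ether attacks U-C4 and U-O1 closes on the siloxy-stabilised U-C2; this is an inverse-demand oxa-[4+2] cycloaddition (or Mukaiyama–Michael addition then ketalisation) of the type known for acid-catalysed reactions of in situ ortho-quinone methides with enol ethers, enamides and styrenes. Ring C closes as the second bond of the cycloaddition, in the stepwise limit by 6-exo-trig attack of the phenol oxygen on the silyloxocarbenium ion. U-C4 is set by the chiral phosphate shielding one face of the bound quinone methide; U-C3 is set by approach with ring B endo and both ether oxygens exo, which places the benzyloxy group trans to ring D, and it stays adjustable because it is α to the carbonyl of the open tautomer 17; U-C2 follows from the Z geometry (ring B equatorial, oxygen axial), is anomeric and mobile, and is reset in steps 8 and 9. The step needs U-C3 rather than U-C2 to bond to U-C4, secured because only a cation at U-C2 is stabilised by both the siloxy oxygen and the 4-benzyloxyphenyl ring; it also needs face selectivity at U-C4, secured by the catalyst and backed by the fact that the U-C4 epimers are diastereomers (epicatechin unit) and can be separated. Molecular sieves take up the released water so that the excess silyl enol ether is not hydrolysed, and buffered aqueous acetic acid then cleaves silyl ketal 15 to hemiketal 16.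

Step 8
Reactants: 16 3,4-trans hemiketal
Product: 18 (1S,2R,3R)-2-(benzyloxy)-1-[4-(benzyloxy)phenyl]-3-[4-(benzyloxy)-2-hydroxyphenyl]-3-(penta-O-benzylepicatechin-8-yl)propan-1-ol (anti carbinol), via keto-phenol tautomer 17 (not isolated)
Conditions: Zn(BH4)2, Et2O–CH2Cl2, −20 °C to 0 °C; sat. aq NH4Cl
Reagents that add atoms: none
Why: chelation-controlled (Cram chelate) hydride reduction in which ring–chain tautomerism supplies ketone 17, zinc bridges the carbonyl and the α-benzyloxy oxygen, and hydride enters anti to the bulky U-C4 diarylmethyl group to give the anti (erythro) carbinol with U-C2 as S, a control element that does not depend on the congested faces of the closed ring.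

Step 9
Reactants: 18 anti carbinol
Product: 20 (2R,3R,4R)-3,7-bis(benzyloxy)-2-[4-(benzyloxy)phenyl]-4-(penta-O-benzylepicatechin-8-yl)chroman (octa-O-benzyl target), via alkoxyphosphonium zwitterion 19 (not isolated)
Conditions: PPh3, DIAD, THF, 0 °C to rt
Reagents that add atoms: none
Why: intramolecular Mitsunobu etherification, a ring closure precedented in flavan and flavan-3-ol synthesis, in which the phenoxide displaces the alkoxyphosphonium group in a 6-exo-tet SN2 step with inversion, turning the (S)-carbinol into (2R) and hence the 2,3-cis-3,4-trans ring C.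

Step 10
Reactants: 20 octa-O-benzyl target
Product: 21 epiguibourtinidol-(4β→8)-epicatechin, (2R,3R,4R)-4-[(2R,3R)-2-(3,4-dihydroxyphenyl)-3,5,7-trihydroxychroman-8-yl]-2-(4-hydroxyphenyl)chroman-3,7-diol
Conditions: H2 (1 atm), Pd(OH)2/C, THF–MeOH, rt
Reagents that add atoms: none
Why: hydrogenolysis of the eight benzyl ethers, the standard last step for benzylated proanthocyanidins, which under neutral conditions at 1 atm should leave the cyclic benzylic ethers, the U-C4–L-C8 bond and all five stereocentres untouched.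

**Compound list**

1 | (−)-epicatechin | Oc1cc(O)c2c(c1)O[C@H](c1ccc(O)c(O)c1)[C@H](O)C2 | starting material
2 | 5,7,3',4'-tetra-O-benzyl-(−)-epicatechin | c3c(OCc5ccccc5)cc(OCc5ccccc5)c4c3O[C@H](c3ccc(OCc5ccccc5)c(OCc5ccccc5)c3)[C@H](O)C4 | intermediate
3 | 3,5,7,3',4'-penta-O-benzyl-(−)-epicatechin | c3c(OCc5ccccc5)cc(OCc5ccccc5)c4c3O[C@H](c3ccc(OCc5ccccc5)c(OCc5ccccc5)c3)[C@H](OCc5ccccc5)C4 | intermediate
4 | 8-bromo-3,5,7,3',4'-penta-O-benzyl-(−)-epicatechin | Brc3c(OCc5ccccc5)cc(OCc5ccccc5)c4c3O[C@H](c3ccc(OCc5ccccc5)c(OCc5ccccc5)c3)[C@H](OCc5ccccc5)C4 | intermediate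
5 | 4-(benzyloxy)-2-hydroxybenzaldehyde | O=Cc1ccc(OCc2ccccc2)cc1O | starting material
6 | 8-lithio-3,5,7,3',4'-penta-O-benzyl-(−)-epicatechin | [Li]c3c(OCc5ccccc5)cc(OCc5ccccc5)c4c3O[C@H](c3ccc(OCc5ccccc5)c(OCc5ccccc5)c3)[C@H](OCc5ccccc5)C4 | intermediate
7 | sodium 5-(benzyloxy)-2-formylphenolate | [Na+].[O-]c1cc(OCc2ccccc2)ccc1C=O | intermediate
8 | [4-(benzyloxy)-2-hydroxyphenyl](penta-O-benzylepicatechin-8-yl)methanol, carbinol epimers | Oc1cc(OCc5ccccc5)ccc1C(O)c3c(OCc5ccccc5)cc(OCc5ccccc5)c4c3O[C@H](c3ccc(OCc5ccccc5)c(OCc5ccccc5)c3)[C@H](OCc5ccccc5)C4 | intermediate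
9 | 2-(benzyloxy)-N-methoxy-N-methylacetamide | CON(C)C(=O)COCc1ccccc1 | starting material
10 | 4-(benzyloxy)phenylmagnesium bromide (THF solution) | Br[Mg]c1ccc(OCc2ccccc2)cc1 | starting material
11 | bromomagnesium salt of the tetrahedral N-methoxy-N-methyl hemiaminal | CON(C)C(O[Mg]Br)(COCc1ccccc1)c1ccc(OCc2ccccc2)cc1 | intermediate
12 | 2-(benzyloxy)-1-[4-(benzyloxy)phenyl]ethanone | O=C(COCc1ccccc1)c1ccc(OCc2ccccc2)cc1 | intermediate
13 | (Z)-{2-(benzyloxy)-1-[4-(benzyloxy)phenyl]ethenyl}oxy(trimethyl)silane | C[Si](C)(C)O/C(c1ccc(OCc2ccccc2)cc1)=C\OCc1ccccc1 | intermediate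
14 | (E)-ortho-quinone methide: 3-(benzyloxy)-6-[(penta-O-benzylepicatechin-8-yl)methylidene]cyclohexa-2,4-dien-1-one | O=C1C=C(OCc5ccccc5)C=C/C1=C\c3c(OCc5ccccc5)cc(OCc5ccccc5)c4c3O[C@H](c3ccc(OCc5ccccc5)c(OCc5ccccc5)c3)[C@H](OCc5ccccc5)C4 | intermediate
15 | trimethylsilyl ketal of 16 (siloxy group cis to the U-C3 benzyloxy group, 3,4-trans) | O(Cc5ccccc5)c1ccc([C@]2(O[Si](C)(C)C)Oc3cc(OCc5ccccc5)ccc3[C@H](c3c(OCc5ccccc5)cc(OCc5ccccc5)c4c3O[C@H](c3ccc(OCc5ccccc5)c(OCc5ccccc5)c3)[C@H](OCc5ccccc5)C4)[C@H]2OCc5ccccc5)cc1 | intermediate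
16 | (2S,3R,4R)-3,7-bis(benzyloxy)-2-[4-(benzyloxy)phenyl]-4-(penta-O-benzylepicatechin-8-yl)chroman-2-ol (hydroxyl axial, cis to the U-C3 ether; 3,4-trans; anomeric centre mobile) | O(Cc5ccccc5)c1ccc([C@]2(O)Oc3cc(OCc5ccccc5)ccc3[C@H](c3c(OCc5ccccc5)cc(OCc5ccccc5)c4c3O[C@H](c3ccc(OCc5ccccc5)c(OCc5ccccc5)c3)[C@H](OCc5ccccc5)C4)[C@H]2OCc5ccccc5)cc1 | intermediate
17 | (2R,3R)-2-(benzyloxy)-1-[4-(benzyloxy)phenyl]-3-[4-(benzyloxy)-2-hydroxyphenyl]-3-(penta-O-benzylepicatechin-8-yl)propan-1-one | O=C(c1ccc(OCc5ccccc5)cc1)[C@H](OCc5ccccc5)[C@@H](c3c(OCc5ccccc5)cc(OCc5ccccc5)c4c3O[C@H](c3ccc(OCc5ccccc5)c(OCc5ccccc5)c3)[C@H](OCc5ccccc5)C4)c1ccc(OCc5ccccc5)cc1O | intermediate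
18 | (1S,2R,3R)-2-(benzyloxy)-1-[4-(benzyloxy)phenyl]-3-[4-(benzyloxy)-2-hydroxyphenyl]-3-(penta-O-benzylepicatechin-8-yl)propan-1-ol | O[C@@H](c1ccc(OCc5ccccc5)cc1)[C@H](OCc5ccccc5)[C@@H](c3c(OCc5ccccc5)cc(OCc5ccccc5)c4c3O[C@H](c3ccc(OCc5ccccc5)c(OCc5ccccc5)c3)[C@H](OCc5ccccc5)C4)c1ccc(OCc5ccccc5)cc1O | intermediate
19 | alkoxy(triphenyl)phosphonium phenoxide zwitterion of 18 | c6ccccc6[P+](c6ccccc6)(c6ccccc6)O[C@@H](c1ccc(OCc5ccccc5)cc1)[C@H](OCc5ccccc5)[C@@H](c3c(OCc5ccccc5)cc(OCc5ccccc5)c4c3O[C@H](c3ccc(OCc5ccccc5)c(OCc5ccccc5)c3)[C@H](OCc5ccccc5)C4)c1ccc(OCc5ccccc5)cc1[O-] | intermediate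
20 | (2R,3R,4R)-3,7-bis(benzyloxy)-2-[4-(benzyloxy)phenyl]-4-(penta-O-benzylepicatechin-8-yl)chroman (2,3-cis-3,4-trans) | O(Cc5ccccc5)c1ccc([C@H]2Oc3cc(OCc5ccccc5)ccc3[C@H](c3c(OCc5ccccc5)cc(OCc5ccccc5)c4c3O[C@H](c3ccc(OCc5ccccc5)c(OCc5ccccc5)c3)[C@H](OCc5ccccc5)C4)[C@H]2OCc5ccccc5)cc1 | intermediate
21 | epiguibourtinidol-(4β→8)-epicatechin (CNP0118995.2) | Oc1ccc([C@H]2Oc3cc(O)ccc3[C@H](c3c(O)cc(O)c4c3O[C@H](c3ccc(O)c(O)c3)[C@H](O)C4)[C@H]2O)cc1 | target

**Count**

Total: 10 steps. Longest linear sequence: 8 steps (steps 1, 2, 3, 4, 7, 8, 9, 10) from (−)-epicatechin.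

**Steps most likely to fail**

Step 7. The risk is weak face discrimination at U-C4 because the chiral ring D substituent may oppose the catalyst, low 3,4-trans selectivity at U-C3, and acid-promoted loss of the silyl enol ether before it adds. The fallback sets out from 8 and returns at 16. It replaces kinetic catalyst control by thermodynamic control in a lactone and chromatographic separation of diastereomers. Quinone methide 14 is generated from 8 with diphenyl hydrogen phosphate in the presence of the silyl ketene acetal (Z)-[2-(benzyloxy)-1-methoxyethenyl]oxy(trimethyl)silane F1 (from methyl 2-(benzyloxy)acetate, LDA, Me3SiCl). The Mukaiyama–Michael adduct, methyl 2-(benzyloxy)-3-[4-(benzyloxy)-2-hydroxyphenyl]-3-(penta-O-benzylepicatechin-8-yl)propanoate F2, is lactonised (TsOH, toluene) and equilibrated with DBU to the 3,4-trans dihydrocoumarin (3R,4R)-3,7-bis(benzyloxy)-4-(penta-O-benzylepicatechin-8-yl)chroman-2-one F3. Its U-C4 epimer is a diastereomer and is removed by chromatography. Addition of Grignard reagent 10 to the lactone carbonyl at −78 °C then gives 16.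

Step 9. The risk is ionisation of the 4-benzyloxybenzylic alkoxyphosphonium ion before displacement, which would erase the inversion and let the ring close under thermodynamic control toward the 2,3-trans isomer, or elimination.

Step 4. The risk is slow addition of the hindered, doubly ortho-substituted aryllithium to an aldehyde deactivated as its phenoxide, so that 6 is protonated back to 3. The fallback sets out from 5 and returns at 8. Aldehyde 5 is allylated (allyl bromide, K2CO3, DMF) to 2-(allyloxy)-4-(benzyloxy)benzaldehyde F4. This neutral, more electrophilic aldehyde takes up aryllithium 6 at −78 °C to give [2-(allyloxy)-4-(benzyloxy)phenyl](penta-O-benzylepicatechin-8-yl)methanol F5. The allyl ether is then removed under neutral conditions with Pd(PPh3)4 (zerovalent palladium) and morpholine in THF to give 8.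

**Further compounds**

F1 | step 7 | (Z)-[2-(benzyloxy)-1-methoxyethenyl]oxy(trimethyl)silane | CO/C(O[Si](C)(C)C)=C/OCc1ccccc1
F2 | step 7 | methyl 2-(benzyloxy)-3-[4-(benzyloxy)-2-hydroxyphenyl]-3-(penta-O-benzylepicatechin-8-yl)propanoate (diastereomer mixture at the two new centres) | COC(=O)C(OCc5ccccc5)C(c3c(OCc5ccccc5)cc(OCc5ccccc5)c4c3O[C@H](c3ccc(OCc5ccccc5)c(OCc5ccccc5)c3)[C@H](OCc5ccccc5)C4)c1ccc(OCc5ccccc5)cc1O
F3 | step 7 | (3R,4R)-3,7-bis(benzyloxy)-4-(penta-O-benzylepicatechin-8-yl)chroman-2-one | O=C2Oc3cc(OCc5ccccc5)ccc3[C@H](c3c(OCc5ccccc5)cc(OCc5ccccc5)c4c3O[C@H](c3ccc(OCc5ccccc5)c(OCc5ccccc5)c3)[C@H](OCc5ccccc5)C4)[C@H]2OCc5ccccc5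
F4 | step 4 | 2-(allyloxy)-4-(benzyloxy)benzaldehyde | C=CCOc1cc(OCc2ccccc2)ccc1C=O
F5 | step 4 | [2-(allyloxy)-4-(benzyloxy)phenyl](penta-O-benzylepicatechin-8-yl)methanol (carbinol epimers) | C=CCOc1cc(OCc5ccccc5)ccc1C(O)c3c(OCc5ccccc5)cc(OCc5ccccc5)c4c3O[C@H](c3ccc(OCc5ccccc5)c(OCc5ccccc5)c3)[C@H](OCc5ccccc5)C4
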